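**Retrosynthetic overview**
- The target is (R)-cryptostictic acid, a depsidone. The seven-membered dioxepinone ring is closed last, by direct dehydrogenative phenol O–C coupling of a fully functionalised depside: the A-ring 2-OH bonds to the B-ring C–H para to the free B-ring phenol (no halide, no separate lactonisation).
- The depside ester is made before the ether, from an A-ring salicylic acid and a B-ring 5,7-dihydroxyphthalide acetal.
- The five-membered lactol ring is formed first, by spontaneous ring closure of a 2-formylbenzoic acid (directed ortho-metalation/carboxylation of 3,5-dimethoxy-4-methylbenzaldehyde).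
- The labile C-3 centre is fixed as (R) in a separable (S)-1-phenylethyl acetal and released at the end by neutral hydrogenolysis, which also frees the CH2OH.
- The A ring comes from 3,5-dimethoxytoluene (lithiation/benzyloxymethylation, mono-demethylation, ortho-formylation, oxidation).

Assumption: the only stereocentre is the C-3 hemiacylal carbon, which epimerises by ring–chain tautomerism in acid or base; it is therefore carried as an acetal and released only in the last, neutral step, and the product is kept cold, neutral and aprotic.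

**Route**

Step 1
Reactants: 1 3,5-dimethoxy-4-methylbenzaldehyde
Product: 5 rac-3-hydroxy-5,7-dimethoxy-6-methyl-2-benzofuran-1(3H)-one, via lithium α-amino alkoxide 2 (not isolated), via ring-lithiated alkoxide 3 (not isolated), via open-chain formyl acid 4 (not isolated)
Conditions: Me2N(CH2)2N(Me)Li (1.1 equiv), THF, −20 °C; n-BuLi (3 equiv), −20 → 0 °C; CO2, −78 °C → rt; 2 M HCl
Reagents that add atoms: carbon dioxide, O=C=O
Why: Comins-type α-amino-alkoxide directed ortho-metalation lithiates C-2 (flanked by the masked CHO and an OMe; C-2 and C-6 are equivalent), carboxylation and acidic work-up give the 2-formylbenzoic acid, which closes spontaneously to the lactol (ring–chain tautomerism; racemic at C-3 at this stage).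

Step 2
Reactants: 5 rac-3-hydroxy-5,7-dimethoxy-6-methyl-2-benzofuran-1(3H)-one
Product: 6 rac-3,5,7-trihydroxy-6-methyl-2-benzofuran-1(3H)-one
Conditions: BBr3 (4 equiv), CH2Cl2, −78 °C → rt; H2O, 0 °C
Reagents that add atoms: none
Why: BBr3 demethylation cleaves both aryl methyl ethers (the C-7 OMe is chelation-activated by the lactone carbonyl) and the aqueous quench returns the lactol, still racemic.

Step 3
Reactants: 6 rac-3,5,7-trihydroxy-6-methyl-2-benzofuran-1(3H)-one; 7 (S)-1-phenylethanol
Product: 9 (3R)-5,7-dihydroxy-6-methyl-3-[(1S)-1-phenylethoxy]-2-benzofuran-1(3H)-one, via (3S)-epimer 8 (not isolated)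
Conditions: 7 (3 equiv), PPTS (10 mol%), 4 Å MS, PhMe/THF, 45 °C; 9 separated by chromatography or crystallisation, the (3S)-rich remainder returned to the same conditions
Reagents that add atoms: (S)-1-phenylethanol 7, C[C@H](O)c1ccccc1
Why: acid-catalysed pseudo-ester (acetal) formation at the hemiacylal is reversible through an acyloxycarbenium ion, so the two C-3 epimers are interconverting diastereomers and (3R) is set by separating the (3R,1′S) acetal and recycling the other (auxiliary-based dynamic resolution; the C-3 assignment is to be confirmed by X-ray).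

Step 4
Reactants: 10 3,5-dimethoxytoluene; 11 benzyl chloromethyl ether
Product: 13 2-[(benzyloxy)methyl]-1,3-dimethoxy-5-methylbenzene, via 2,6-dimethoxy-4-methylphenyllithium 12 (not isolated)
Conditions: n-BuLi (1.1 equiv), THF, 0 °C → rt; 11, −78 °C → rt
Reagents that add atoms: benzyl chloromethyl ether 11, ClCOCc1ccccc1
Why: directed ortho-metalation removes the proton between the two OMe groups and SN2 alkylation with the α-chloro ether installs the future CH2OH carbon already as its benzyl ether.

Step 5
Reactants: 13 2-[(benzyloxy)methyl]-1,3-dimethoxy-5-methylbenzene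
Product: 14 2-[(benzyloxy)methyl]-3-methoxy-5-methylphenol
Conditions: KPPh2 (1.3 equiv, 0.5 M in THF), THF, 25 → 60 °C; 1 M HCl
Reagents that add atoms: none
Why: SN2 demethylation of an aryl methyl ether by diphenylphosphide; the two OMe groups are equivalent, the phenoxide formed blocks a second cleavage, and the benzyl alkyl ether (alkoxide leaving group) is not attacked.

Step 6
Reactants: 14 2-[(benzyloxy)methyl]-3-methoxy-5-methylphenol
Product: 16 3-[(benzyloxy)methyl]-2-hydroxy-4-methoxy-6-methylbenzaldehyde, via hydroxymethyl phenol 15 (not isolated)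
Conditions: MgCl2, Et3N, (CH2O)n, MeCN, reflux; 1 M HCl
Reagents that add atoms: formaldehyde (as paraformaldehyde), C=O
Why: magnesium-mediated ortho-formylation (Casnati–Skattebøl) delivers formaldehyde only to the single free ortho position of the Mg phenoxide, and the resulting benzylic alkoxide is oxidised in situ by hydride transfer to a second formaldehyde.

Step 7
Reactants: 16 3-[(benzyloxy)methyl]-2-hydroxy-4-methoxy-6-methylbenzaldehyde
Product: 17 3-[(benzyloxy)methyl]-2-hydroxy-4-methoxy-6-methylbenzoic acid
Conditions: NaClO2, NaH2PO4, 2-methyl-2-butene, t-BuOH/H2O, 0 °C → rt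
Reagents that add atoms: sodium chlorite, [Na+].[O-]Cl=O
Why: Pinnick oxidation converts the hindered salicylaldehyde to the acid without touching the benzyl ether, with the alkene scavenging HOCl so the electron-rich ring is not chlorinated.

Step 8
Reactants: 17 3-[(benzyloxy)methyl]-2-hydroxy-4-methoxy-6-methylbenzoic acid; 9 (3R)-5,7-dihydroxy-6-methyl-3-[(1S)-1-phenylethoxy]-2-benzofuran-1(3H)-one
Product: 19 (3R)-7-hydroxy-6-methyl-1-oxo-3-[(1S)-1-phenylethoxy]-1,3-dihydro-2-benzofuran-5-yl 3-[(benzyloxy)methyl]-2-hydroxy-4-methoxy-6-methylbenzoate, via O-acylisourea 18 (not isolated)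
Conditions: DCC (1.1 equiv), DMAP (5 mol%), CH2Cl2, 0 °C → rt
Reagents that add atoms: none
Why: Steglich esterification acylates the C-5 OH of 9 (para to the lactone carbonyl, acidic and unchelated) in preference to the chelated C-7 OH and the acid's own chelated 2-OH, and the neutral conditions leave the C-3 acetal configuration untouched.

Step 9
Reactants: 19 (3R)-7-hydroxy-6-methyl-1-oxo-3-[(1S)-1-phenylethoxy]-1,3-dihydro-2-benzofuran-5-yl 3-[(benzyloxy)methyl]-2-hydroxy-4-methoxy-6-methylbenzoate
Product: 21 (1R)-11-[(benzyloxy)methyl]-4-hydroxy-10-methoxy-5,8-dimethyl-1-[(1S)-1-phenylethoxy]-1H-2,6,12-trioxabenzo[5,6]cyclohepta[1,2-e]indene-3,7-dione, via cyclohexadienone tautomer 20 (not isolated)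
Conditions: activated MnO2 (15 equiv), CH2Cl2 (2 mM), rt, dark
Reagents that add atoms: none
Why: Proposed new method: MnO2 as a surface one-electron oxidant converts the two chelated phenols (A-ring 2-OH, B-ring 7-OH) into phenoxyl radicals, and the A-ring oxygen radical combines through the E-ester rotamer with the B-ring radical at C-4, the only open position and para to the B-ring oxygen (both ortho positions are blocked), closing the seven-membered ring as dienone 20, which tautomerises to the phenol; the closest known reaction types are the MnO2 oxidative cyclisation of halogenated depsides to depsidones and the Hay para C–O coupling of 2,6-disubstituted phenols; no stereocentre is formed and the neutral anhydrous medium does not disturb C-3.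

Step 10
Reactants: 21 (1R)-11-[(benzyloxy)methyl]-4-hydroxy-10-methoxy-5,8-dimethyl-1-[(1S)-1-phenylethoxy]-1H-2,6,12-trioxabenzo[5,6]cyclohepta[1,2-e]indene-3,7-dione
Product: 22 (1R)-1,4-dihydroxy-11-(hydroxymethyl)-10-methoxy-5,8-dimethyl-1H-2,6,12-trioxabenzo[5,6]cyclohepta[1,2-e]indene-3,7-dione [(R)-cryptostictic acid]
Conditions: H2 (1 atm), Pd(OH)2/C, EtOAc, 0 → 20 °C, stopped at full conversion; filter, evaporate below 25 °C
Reagents that add atoms: none
Why: catalytic hydrogenolysis cleaves the unhindered PhCH2–O and PhCH(Me)–O bonds and not the bonds at C-3 or the hindered ArCH2–O bond on the fully substituted ring, so the lactol is released with retention as (R) under neutral aprotic conditions that do not open it.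

**Compound list**
1 | 3,5-dimethoxy-4-methylbenzaldehyde | COc1cc(C=O)cc(OC)c1C | starting material
2 | lithium (3,5-dimethoxy-4-methylphenyl)[(2-(dimethylamino)ethyl)(methyl)amino]methanolate | [Li+].[O-]C(N(C)CCN(C)C)c1cc(OC)c(C)c(OC)c1 | intermediate
3 | C-2 ring-lithiated derivative of 2 | [Li+].[O-]C(N(C)CCN(C)C)c1cc(OC)c(C)c(OC)c1[Li] | intermediate
4 | 6-formyl-2,4-dimethoxy-3-methylbenzoic acid | COc1cc(C=O)c(C(=O)O)c(OC)c1C | intermediate
5 | rac-3-hydroxy-5,7-dimethoxy-6-methyl-2-benzofuran-1(3H)-one | COc1cc2c(c(OC)c1C)C(=O)OC2O | intermediate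
6 | rac-3,5,7-trihydroxy-6-methyl-2-benzofuran-1(3H)-one | Cc1c(O)cc2c(c1O)C(=O)OC2O | intermediate
7 | (S)-1-phenylethanol | C[C@H](O)c1ccccc1 | starting material
8 | (3S)-5,7-dihydroxy-6-methyl-3-[(1S)-1-phenylethoxy]-2-benzofuran-1(3H)-one (recycled epimer) | Cc1c(O)cc2c(c1O)C(=O)O[C@@H]2O[C@@H](C)c1ccccc1 | intermediate
9 | (3R)-5,7-dihydroxy-6-methyl-3-[(1S)-1-phenylethoxy]-2-benzofuran-1(3H)-one | Cc1c(O)cc2c(c1O)C(=O)O[C@H]2O[C@@H](C)c1ccccc1 | intermediate
10 | 3,5-dimethoxytoluene | COc1cc(C)cc(OC)c1 | starting material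
11 | benzyl chloromethyl ether | ClCOCc1ccccc1 | starting material
12 | 2,6-dimethoxy-4-methylphenyllithium | [Li]c1c(OC)cc(C)cc1OC | intermediate
13 | 2-[(benzyloxy)methyl]-1,3-dimethoxy-5-methylbenzene | COc1cc(C)cc(OC)c1COCc1ccccc1 | intermediate
14 | 2-[(benzyloxy)methyl]-3-methoxy-5-methylphenol | COc1cc(C)cc(O)c1COCc1ccccc1 | intermediate
15 | 2-[(benzyloxy)methyl]-6-(hydroxymethyl)-3-methoxy-5-methylphenol | COc1cc(C)c(CO)c(O)c1COCc1ccccc1 | intermediate
16 | 3-[(benzyloxy)methyl]-2-hydroxy-4-methoxy-6-methylbenzaldehyde | COc1cc(C)c(C=O)c(O)c1COCc1ccccc1 | intermediate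
17 | 3-[(benzyloxy)methyl]-2-hydroxy-4-methoxy-6-methylbenzoic acid | COc1cc(C)c(C(=O)O)c(O)c1COCc1ccccc1 | intermediate
18 | O-acylisourea of 17 with DCC | COc1cc(C)c(C(=O)OC(=NC2CCCCC2)NC2CCCCC2)c(O)c1COCc1ccccc1 | intermediate
19 | (3R)-7-hydroxy-6-methyl-1-oxo-3-[(1S)-1-phenylethoxy]-1,3-dihydro-2-benzofuran-5-yl 3-[(benzyloxy)methyl]-2-hydroxy-4-methoxy-6-methylbenzoate (depside) | COc1cc(C)c(C(=O)Oc2cc3c(c(O)c2C)C(=O)O[C@H]3O[C@@H](C)c2ccccc2)c(O)c1COCc1ccccc1 | intermediate
20 | 4-aryloxy-cyclohexa-2,5-dienone tautomer of 21 (phthalide C-4 sp3, C-7 ketone) | COc1cc(C)c2c(c1COCc1ccccc1)OC1C(OC2=O)=C(C)C(=O)C3=C1[C@H](O[C@@H](C)c1ccccc1)OC3=O | intermediate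
21 | (1R)-11-[(benzyloxy)methyl]-4-hydroxy-10-methoxy-5,8-dimethyl-1-[(1S)-1-phenylethoxy]-1H-2,6,12-trioxabenzo[5,6]cyclohepta[1,2-e]indene-3,7-dione (O-benzyl cryptostictic acid 1-phenylethyl pseudo-ester) | COc1cc(C)c2c(c1COCc1ccccc1)Oc1c(c(C)c(O)c3c1[C@H](O[C@@H](C)c1ccccc1)OC3=O)OC2=O | intermediate
22 | (1R)-1,4-dihydroxy-11-(hydroxymethyl)-10-methoxy-5,8-dimethyl-1H-2,6,12-trioxabenzo[5,6]cyclohepta[1,2-e]indene-3,7-dione, (R)-cryptostictic acid | COc1cc(C)c2c(c1CO)Oc1c(c(C)c(O)c3c1[C@H](O)OC3=O)OC2=O | target

**Step count and risks**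

Total: 10 steps (B ring: steps 1–3; A ring: steps 4–7; union and endgame: steps 8–10). Longest linear sequence: 7 steps (steps 4–10). Step 3 is yield-limited to about half per pass before recycling of 8.

The three steps most likely to fail are 9, 10 and 8.

Step 9 is the riskiest. Both phenols are hydrogen-bonded to carbonyls and hard to oxidise, the ortho-alkyl groups can divert the phenoxyl radicals to quinone methides, and the product (a para-aryloxyphenol) is easier to oxidise than the starting depside. The fallback sets out from depside 19 and rejoins at 21. Irradiation of 19 (300 nm, MeCN, rt) effects a photo-Fries 1,3-acyl shift to the free ortho carbon C-4, giving the benzophenone (3R)-4-{3-[(benzyloxy)methyl]-2-hydroxy-4-methoxy-6-methylbenzoyl}-5,7-dihydroxy-6-methyl-3-[(1S)-1-phenylethoxy]-2-benzofuran-1(3H)-one F1. Oxidation of F1 (Ag2O, benzene, rt) closes a five-membered O–C bond at the acyl-bearing carbon of the now free resorcinol ring to give the spiro grisa-3′,5′-diene-2′,3-dione F2. Warming F2 in toluene (80–110 °C) moves the acyl group from carbon to the adjacent dienone oxygen with re-aromatisation and delivers depsidone 21.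

Step 10 can fail by over-reduction (ArCH2OH to ArCH3, or hydrogenolysis at C-3) or by epimerisation of the freed lactol on the catalyst. The fallback sets out from 21 and rejoins at 22. Aqueous TFA (TFA/H2O 9:1, 0 °C) solvolyses both benzylic C–O bonds to give racemic cryptostictic acid F3. Acylative dynamic kinetic resolution (Ac2O, i-Pr2NEt, chiral isothiourea or chiral DMAP catalyst of the antipode that acylates the (R)-lactol, CHCl3, 0 °C) gives the (1R)-1-acetoxy-11-(acetoxymethyl) diacetate F4, the lactol epimerising through its open formyl-carboxylate while only one enantiomer is acylated. Lipase-mediated alcoholysis (CAL-B, n-BuOH, MTBE, 25 °C) then removes both acetates by acyl–oxygen cleavage, giving 22 with retention.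

Step 8 couples a 2,6-disubstituted salicylic acid with a hindered phenol; N-acylurea formation or low conversion is the likely failure. The fallback sets out from acid 17 and rejoins at 19. Acetone/TFAA/TFA (0 °C → rt) converts 17 into 8-[(benzyloxy)methyl]-7-methoxy-2,2,5-trimethyl-4H-1,3-benzodioxin-4-one F5. Photolysis of F5 (300 nm, CH2Cl2, rt) in the presence of phenol 9 generates the quinoketene, which is trapped by the C-5 OH to give depside 19 with the A-ring 2-OH already free.

Further compounds
F1 | step 9 | (3R)-4-{3-[(benzyloxy)methyl]-2-hydroxy-4-methoxy-6-methylbenzoyl}-5,7-dihydroxy-6-methyl-3-[(1S)-1-phenylethoxy]-2-benzofuran-1(3H)-one | COc1cc(C)c(C(=O)c2c(O)c(C)c(O)c3c2[C@H](O[C@@H](C)c2ccccc2)OC3=O)c(O)c1COCc1ccccc1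
F2 | step 9 | spiro grisa-3′,5′-diene-2′,3-dione (A-ring benzofuran-3-one spiro-fused at C-4 of the dearomatised phthalide ring; C-5 ketone, C-7 enol OH, (3R)-acetal retained) | COc1cc(C)c2C(=O)C3(Oc2c1COCc1ccccc1)C(=O)C(C)=C(O)C1=C3[C@H](O[C@@H](C)c3ccccc3)OC1=O
F3 | step 10 | rac-cryptostictic acid | COc1cc(C)c2c(c1CO)Oc1c(c(C)c(O)c3c1C(O)OC3=O)OC2=O
F4 | step 10 | (1R)-1-acetoxy-11-(acetoxymethyl)-4-hydroxy-10-methoxy-5,8-dimethyl-1H-2,6,12-trioxabenzo[5,6]cyclohepta[1,2-e]indene-3,7-dione | COc1cc(C)c2c(c1COC(C)=O)Oc1c(c(C)c(O)c3c1[C@H](OC(C)=O)OC3=O)OC2=O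
F5 | step 8 | 8-[(benzyloxy)methyl]-7-methoxy-2,2,5-trimethyl-4H-1,3-benzodioxin-4-one | COc1cc(C)c2C(=O)OC(C)(C)Oc2c1COCc1ccccc1
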